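## The problem

Compound 18 joins a 7-methoxy-2,2-dimethyl-2H-chromene and a 5-acetyl-6-hydroxybenzofuran through a branched four-carbon chain. Chromene C6 carries a tertiary carbinol carbon (OH, CH3), which is followed by a CH2 and a methyl-bearing methine bonded to benzofuran C2. Both stereocentres are S and stand 1,3 to each other on an open chain. The fully substituted carbinol carbon is the harder one, and open-chain 1,3-induction between the two cannot be relied on. The carbinol is tertiary and benzylic, with an ortho methoxy group and a para ring oxygen, so it ionises or dehydrates with traces of acid. The chromene double bond excludes hydrogenation and strong electrophiles, and the methine must not pass through an activated, enolisable carbonyl stage under forcing base. A free phenol chelated to an aryl methyl ketone has to be present at the end.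

The enabling feature is the string carbinol O – carbinol C – CH2 – methine – benzofuran C2. With C2 at the carboxyl oxidation level this string is a γ-lactone, and its unsaturated form is a 3,5-dimethylbutenolide whose γ-carbon (C5) is the carbinol carbon and whose carbonyl carbon is the future benzofuran C2. The chromene C6–carbinol bond is then the bond between an aryl bromide and the γ-terminus of a furanolate, and once the lactone ring exists the quaternary centre can direct the methine across the ring.

## Retrosynthesis

**Benzofuran (18 to 14 and 16).** The O1–C2 and C3–C3a bonds of the benzofuran are cut, leading through the alkynylphenol 17 to the terminal alkyne 14 and the ortho-iodophenol 16. Both bonds form in one flask under amine base, and neither the carbinol nor the phenols need protection. Cutting the methine–C2 bond instead would require a stereocontrolled C–C bond formation next to an existing carbinol. Alkynol 14 holds all the stereochemistry and none of the benzofuran. The forward reaction must couple and cyclise through the phenol oxygen without the tertiary hydroxyl adding to the alkyne.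

**Iodophenol (16 to 15).** The C5–I bond is cut, giving 2,4-dihydroxyacetophenone 15. The forward step needs iodination ortho to the free 4-hydroxyl and para to the chelated 2-hydroxyl.

**Alkyne to lactone (14 to 13 to 12).** The terminal alkyne carbon is removed (one-carbon homologation of an aldehyde), and the carbinol oxygen is tied to the aldehyde carbon as lactol 13, which is the reduced form of lactone 12. The lactone ring protects the carbinol, supplies the carbon that becomes benzofuran C2, and holds the two stereocentres 1,3 on a five-membered ring. Using the carboxyl level directly would need a silyl ether on the carbinol and an activated ester next to the methine. The forward steps must stop the reduction at the lactol and homologate without epimerising C3.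

**Methine (12 to 11).** The C3–C4 double bond is reinstated, which deletes the methine stereocentre and leaves butenolide 11 with one stereocentre. Forward, hydride must go to C4 and a proton to C3 on the face away from the aryl group. Hydrogenation is excluded by the chromene olefin.

**Key cut (11 to 5 and 9).** The bond between chromene C6 and butenolide C5 is cut, giving bromochromene 5 and racemic butenolide 9, which reacts as its furanolate 10. This is the most convergent cut, since it joins two small pieces that carry no usable stereochemistry and creates the quaternary centre in the bond-forming event. Adding an aryl metal to a methyl ketone would form the same bond without enantiocontrol. The forward reaction has to be γ-selective and enantioface-selective on a planar dienolate.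

**Chromene (5 to 3 to 1 and 2).** The pyran ring is opened at C4–C4a and O1–C2 through the allenylphenol 4 to the aryl propargyl ether 3, which is made from 4-bromo-3-methoxyphenol 1 and the tertiary propargylic chloride 2. The bromine is in place from the start, so no halogenation of an acid- and electrophile-sensitive chromene is needed. The forward rearrangement must go to the ring position para to the methoxy group.

**Butenolide (9 to 8 to 6 and 7).** The C3=C4 double bond is cut by ring-closing metathesis to the methacrylate 8, and the ester C–O bond is cut to but-3-en-2-ol 6 and methacryloyl chloride 7. This is two steps from bulk chemicals, and the racemic alcohol is sufficient.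

## Roads not taken

**Alternative 1:** The benzofuran C2=C3 bond is cut. The precursor is the phosphonium ester A1, an aryl ester of the silylated (2S,4S)-acid on a (2-hydroxybenzyl)triphenylphosphonium salt. An amine base would form the ylide, which attacks the ester carbonyl and expels triphenylphosphine oxide to give the triethylsilyl ether A2 of the target. Desilylation would follow.
- Merits: the ring closure needs no transition metal, and it uses the carboxyl oxidation level. In that respect it is better than the chosen end game, because the carbonyl carbon of lactone 12 could be used without reduction and homologation.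
- Weak points: it is only an end game and offers nothing for either stereocentre. The methine sits α to an activated aryl ester (and to an acid chloride before that) under amine and heat, where ketene formation and enolisation would erode it. The hindered tertiary carbinol must be silylated on a ring-opened hydroxy acid that tends to relactonise. The phosphonium partner carries a free phenol and an acetyl group that the ylide can also attack.
- Comparison: the chosen plan pays one reduction and a diazophosphonate reagent. In return it needs no protecting group and keeps the methine away from activated carbonyl derivatives.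

**Alternative 2:** The methine–benzofuran C2 bond is cut. The benzofuran-2-ylboronate A4 would add to the E-crotonyl ketone A3 under Rh(acac)(C2H4)2 (monovalent rhodium) and a chiral diene or BINAP, giving ketone A5 with the methine set.
- Merits: asymmetric conjugate addition of aryl boron reagents to enones is a mature reaction class with a predictable sense of induction. On certainty of the key step this road is better than the chosen one, whose key step has no enantioselective precedent.
- Weak points: 2-heteroarylboron reagents of this kind protodeboronate readily under the aqueous basic conditions. The carbinol would then come from adding a methyl nucleophile to A5 to give the protected carbinol A6, with only a remote β-stereocentre and no chelating group to control it, so the harder centre is left uncontrolled. The ketal in A6 must be removed with acid in the presence of the acid-labile tertiary benzylic alcohol and the chromene.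
- Comparison: the chosen plan sets the quaternary centre first and lets the lactone ring relay it to the methine, and it carries no protecting groups. Against the better precedent of this alternative it can offer a resolution fallback that uses the known racemic arylation.

**Alternative 3:** The carbinol carbon–methyl bond is cut. The secondary benzylic diisopropylcarbamate A7 would be lithiated with s-BuLi and trapped with methylboronic acid pinacol ester A8. The methyl group would then shift from boron to carbon with loss of the carbamate to give the tertiary boronate A9, and oxidation would give A6.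
- Merits: the sequence is stereospecific, and the carbinol configuration derives from a secondary alcohol available by asymmetric ketone reduction. Each centre is under independent reagent control, so the absolute sense is more predictable than in the chosen key step.
- Weak points: s-BuLi is applied late to a substrate with competing acidic sites, namely benzofuran C3–H and chromene C8–H between two oxygens. Electron-rich, ortho-substituted benzylic carbamates form their boronate complexes reversibly, and methyl migrates reluctantly, so stereochemical erosion is likely. A ketal, a silyl ether and a carbamate are carried, and the acidic ketal removal meets the labile carbinol again. The methine still needs its own asymmetric step.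
- Comparison: the chosen plan is far shorter and makes both centres from one catalytic step. It has to accept that this step is new.

Key step: step 5

Remark on the chemistry: which antipode of the binaphthyl phosphine leads to (S)-11 cannot be derived from precedent. Both antipodes are available, and the route is written for the one found to give (S)-11.

## Steps

Step 1
Reactants: 1 4-bromo-3-methoxyphenol; 2 3-chloro-3-methylbut-1-yne
Product: 3 1-bromo-2-methoxy-4-[(2-methylbut-3-yn-2-yl)oxy]benzene
Conditions: DBU, CuCl2·2H2O (cat.), MeCN, 0 °C to rt
Reagents that add atoms: none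
Why: Copper-catalysed O-propargylation of a phenol with a tertiary propargylic chloride; the copper acetylide ionises to an allenylidene-type electrophile that the phenoxide captures on oxygen, and the aryl bromide and methyl ether are spectators.

Step 2
Reactants: 3 1-bromo-2-methoxy-4-[(2-methylbut-3-yn-2-yl)oxy]benzene
Product: 5 6-bromo-7-methoxy-2,2-dimethyl-2H-chromene, via allenylphenol 4 (not isolated)
Conditions: N,N-diethylaniline, 185 °C
Reagents that add atoms: none
Why: Aromatic propargyl Claisen rearrangement, enolisation to 4, 1,5-hydrogen shift and 6π oxa-electrocyclisation; the [3,3] shift should go to the ring carbon para to the methoxy group, because the position between the two oxygens is more crowded (the bromine pushes the methoxy group toward it), which gives the linear chromene.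

Step 3
Reactants: 6 but-3-en-2-ol (racemic); 7 methacryloyl chloride
Product: 8 but-3-en-2-yl 2-methylprop-2-enoate (racemic)
Conditions: Et3N, DMAP (cat.), CH2Cl2, 0 °C to rt
Reagents that add atoms: none
Why: Acylation of a secondary allylic alcohol with an acid chloride under nucleophilic catalysis.

Step 4
Reactants: 8 but-3-en-2-yl 2-methylprop-2-enoate
Product: 9 3,5-dimethylfuran-2(5H)-one (racemic)
Conditions: second-generation Grubbs catalyst (H2IMes)(PCy3)Cl2Ru=CHPh (3 mol%), CH2Cl2 (0.02 M), 40 °C
Reagents that add atoms: none
Why: Ring-closing metathesis; the carbene loads at the monosubstituted allylic olefin and closes onto the methacrylate olefin, the established route to α-methylbutenolides, and loss of ethene and dilution favour ring closure over oligomers.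

Step 5
Reactants: 5 6-bromo-7-methoxy-2,2-dimethyl-2H-chromene; 9 3,5-dimethylfuran-2(5H)-one
Product: 11 (5S)-5-(7-methoxy-2,2-dimethyl-2H-chromen-6-yl)-3,5-dimethylfuran-2(5H)-one, via potassium 3,5-dimethylfuran-2-olate 10 (not isolated)
Conditions: Pd2(dba)3 (2.5 mol%), KenPhos [2-(dicyclohexylphosphino)-2'-(dimethylamino)-1,1'-binaphthyl, one antipode, 6 mol%], K3PO4 (2 equiv), toluene/t-AmOH 4:1, 70 °C, slow addition of 9 (1.5 equiv)
Reagents that add atoms: none
Why: Proposed new method: the C6–Br bond of 5 adds oxidatively to the zerovalent palladium–phosphine complex, K3PO4 converts 9 into the aromatic 2-oxidofuran 10, which displaces bromide on palladium, and reductive elimination from the C5-bound (γ) dienolate forms the chromene C6–C5 bond and restores the conjugated lactone. The closest known reactions are the racemic palladium-catalysed γ-arylation of α-substituted butenolides to 5,5-disubstituted butenolides and the enantioselective α-arylation of α-substituted lactone and ketone enolates with chiral biaryl phosphines; what is new is enantioface selection at the γ-terminus of a planar furanolate. No ring is closed. The one new stereocentre, C5, is controlled by the chiral monophosphine, whose binaphthyl pocket must distinguish the two faces of the furanolate in the carbon-bound intermediate and in the reductive elimination; the O-, C3- and C5-bound forms interconvert, so the selection is made under Curtin–Hammett conditions, and 9 can be racemic because its stereocentre vanishes in 10. The step needs γ over α regioselectivity: both termini carry a methyl, but γ coupling keeps C3=C4 conjugated with the carbonyl and is the observed course for such dienolates with bulky monophosphines, whereas α coupling would give a deconjugated lactone. The ortho-methoxy group slows oxidative addition and reductive elimination, which the electron-rich bulky dialkylbiarylphosphine is chosen to offset, and slow addition of 9 limits Michael self-condensation of the furanolate. Product 11 has no γ-hydrogen, so the base cannot return it to the dienolate and its configuration is safe from enolisation.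

Step 6
Reactants: 11 (5S)-5-(7-methoxy-2,2-dimethyl-2H-chromen-6-yl)-3,5-dimethylfuran-2(5H)-one
Product: 12 (3S,5S)-5-(7-methoxy-2,2-dimethyl-2H-chromen-6-yl)-3,5-dimethyldihydrofuran-2(3H)-one (3-methyl cis to the aryl group)
Conditions: [(Ph3P)CuH]6 (5 mol% Cu), PhMe2SiH (1.5 equiv), t-BuOH (2 equiv), toluene, 0 °C to rt
Reagents that add atoms: none
Why: Copper hydride conjugate reduction, catalytic in copper with a silane as terminal reductant; hydride adds to C4 and the copper enolate is protonated at C3 by the bulky alcohol on the face opposite the aryl group, the larger of the two C5 substituents, which puts the C3 methyl cis to the aryl (3S); the electron-rich chromene olefin is not a substrate for this reagent.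

Step 7
Reactants: 12 (3S,5S)-5-(7-methoxy-2,2-dimethyl-2H-chromen-6-yl)-3,5-dimethyldihydrofuran-2(3H)-one
Product: 13 (3S,5S)-5-(7-methoxy-2,2-dimethyl-2H-chromen-6-yl)-3,5-dimethyltetrahydrofuran-2-ol (both C2 epimers)
Conditions: i-Bu2AlH (1.2 equiv), CH2Cl2, −78 °C; aqueous potassium sodium tartrate
Reagents that add atoms: none
Why: Partial reduction of a lactone to the lactol; the aluminium hemiacetal is stable at −78 °C and is released only on neutral work-up, and C3 is not enolised.

Step 8
Reactants: 13 (3S,5S)-5-(7-methoxy-2,2-dimethyl-2H-chromen-6-yl)-3,5-dimethyltetrahydrofuran-2-ol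
Product: 14 (2S,4S)-2-(7-methoxy-2,2-dimethyl-2H-chromen-6-yl)-4-methylhex-5-yn-2-ol
Conditions: dimethyl (1-diazo-2-oxopropyl)phosphonate (2 equiv), K2CO3, MeOH, 0 °C to rt
Reagents that add atoms: dimethyl (1-diazo-2-oxopropyl)phosphonate, COP(=O)(OC)C(=[N+]=[N-])C(C)=O
Why: Seyferth–Gilbert homologation in the Ohira–Bestmann form, a known reaction of lactols through their open hydroxy aldehydes; the diazomethylphosphonate anion adds to the aldehyde, and loss of dimethyl phosphate and N2 with a 1,2-hydrogen shift gives the terminal alkyne, while the mild carbonate base at low temperature is meant to preserve C3.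

Step 9
Reactants: 15 1-(2,4-dihydroxyphenyl)ethan-1-one
Product: 16 1-(2,4-dihydroxy-5-iodophenyl)ethan-1-one
Conditions: ICl (1.0 equiv), AcOH, rt; recrystallisation
Reagents that add atoms: iodine monochloride, ClI
Why: Electrophilic aromatic iodination; under acidic conditions attack should go to C5, ortho to the free 4-hydroxyl and para to the chelated 2-hydroxyl, since C3 between the two oxygens is more hindered; stoichiometry limits di-iodination and crystallisation removes any 3-iodo isomer.

Step 10
Reactants: 14 (2S,4S)-2-(7-methoxy-2,2-dimethyl-2H-chromen-6-yl)-4-methylhex-5-yn-2-ol; 16 1-(2,4-dihydroxy-5-iodophenyl)ethan-1-one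
Product: 18 1-{6-hydroxy-2-[(2S,4S)-4-hydroxy-4-(7-methoxy-2,2-dimethyl-2H-chromen-6-yl)pentan-2-yl]-1-benzofuran-5-yl}ethan-1-one, via alkynylphenol 17 (not isolated)
Conditions: Pd(PPh3)2Cl2 (5 mol%), CuI (10 mol%), Et3N, DMF, degassed, rt then 60 °C
Reagents that add atoms: none
Why: Sonogashira coupling to 17 followed by 5-endo-dig attack of the ortho phenoxide on the metal-activated alkyne, the standard one-flask benzofuran synthesis from ortho-iodophenols; only the 4-hydroxyl is placed to cyclise, the basic medium spares the acid-labile carbinol and chromene, and neither stereocentre is touched.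

## Compound list

1 | 4-bromo-3-methoxyphenol | COc1cc(O)ccc1Br | starting material
2 | 3-chloro-3-methylbut-1-yne | CC(C)(Cl)C#C | starting material
3 | 1-bromo-2-methoxy-4-[(2-methylbut-3-yn-2-yl)oxy]benzene | COc1cc(OC(C)(C)C#C)ccc1Br | intermediate
4 | 4-bromo-5-methoxy-2-(3-methylbuta-1,2-dien-1-yl)phenol | COc1cc(O)c(C=C=C(C)C)cc1Br | intermediate (not isolated)
5 | 6-bromo-7-methoxy-2,2-dimethyl-2H-chromene | COc1cc2OC(C)(C)C=Cc2cc1Br | intermediate
6 | but-3-en-2-ol (racemic) | CC(O)C=C | starting material
7 | methacryloyl chloride | CC(=C)C(Cl)=O | starting material
8 | but-3-en-2-yl 2-methylprop-2-enoate (racemic) | CC(=C)C(=O)OC(C)C=C | intermediate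
9 | 3,5-dimethylfuran-2(5H)-one (racemic) | CC1=CC(C)OC1=O | intermediate
10 | potassium 3,5-dimethylfuran-2-olate | Cc1cc(C)oc1[O-].[K+] | intermediate (not isolated)
11 | (5S)-5-(7-methoxy-2,2-dimethyl-2H-chromen-6-yl)-3,5-dimethylfuran-2(5H)-one | COc1cc2OC(C)(C)C=Cc2cc1[C@@]1(C)OC(=O)C(C)=C1 | intermediate
12 | (3S,5S)-5-(7-methoxy-2,2-dimethyl-2H-chromen-6-yl)-3,5-dimethyldihydrofuran-2(3H)-one | COc1cc2OC(C)(C)C=Cc2cc1[C@@]1(C)OC(=O)[C@@H](C)C1 | intermediate
13 | (3S,5S)-5-(7-methoxy-2,2-dimethyl-2H-chromen-6-yl)-3,5-dimethyltetrahydrofuran-2-ol (both C2 epimers) | COc1cc2OC(C)(C)C=Cc2cc1[C@@]1(C)OC(O)[C@@H](C)C1 | intermediate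
14 | (2S,4S)-2-(7-methoxy-2,2-dimethyl-2H-chromen-6-yl)-4-methylhex-5-yn-2-ol | COc1cc2OC(C)(C)C=Cc2cc1[C@@](C)(O)C[C@H](C)C#C | intermediate
15 | 1-(2,4-dihydroxyphenyl)ethan-1-one | CC(=O)c1ccc(O)cc1O | starting material
16 | 1-(2,4-dihydroxy-5-iodophenyl)ethan-1-one | CC(=O)c1cc(I)c(O)cc1O | intermediate
17 | 1-{2,4-dihydroxy-5-[(3S,5S)-5-hydroxy-5-(7-methoxy-2,2-dimethyl-2H-chromen-6-yl)-3-methylhex-1-yn-1-yl]phenyl}ethan-1-one | COc1cc2OC(C)(C)C=Cc2cc1[C@@](C)(O)C[C@H](C)C#Cc1cc(C(C)=O)c(O)cc1O | intermediate (not isolated)
18 | 1-{6-hydroxy-2-[(2S,4S)-4-hydroxy-4-(7-methoxy-2,2-dimethyl-2H-chromen-6-yl)pentan-2-yl]-1-benzofuran-5-yl}ethan-1-one | COc1cc2c(cc1[C@@](C)(O)C[C@H](C)c1cc3cc(C(C)=O)c(O)cc3o1)C=CC(C)(C)O2 | target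

## Step count and uncertain steps

Total: 10 steps. Longest linear sequence: 7 steps (1, 2, 5, 6, 7, 8, 10 from compound 1, or 3, 4, 5, 6, 7, 8, 10 from compounds 6 and 7).

**Step 5 (key step, Proposed new method).** The most likely failure is poor enantioface discrimination on the flat furanolate, because the two faces differ only by the positions of two methyl groups. Slow reductive elimination at the doubly hindered carbon is a second risk, with loss of the aryl bromide by reduction and self-condensation of the dienolate. Fallback by known chemistry: from 5 and 9, the arylation is run in its established racemic form with Pd2(dba)3, an achiral bulky phosphine such as 2-(di-tert-butylphosphino)biphenyl, and K3PO4. This gives racemic 5-(7-methoxy-2,2-dimethyl-2H-chromen-6-yl)-3,5-dimethylfuran-2(5H)-one F1, which is resolved by preparative chromatography on a chiral stationary phase. The S enantiomer returns to the route as 11, and the (R)-butenolide F2 is set aside.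

**Step 6.** Facial selectivity in the protonation of the copper enolate may be low, since the aryl and methyl groups at C5 differ less in effective size than the substituents of a γ-monosubstituted lactone. Fallback: the stereo-determining event is moved from enolate protonation to syn addition of hydrogen under catalyst control. From 11, hydrogenation with Ru(OAc)2(BINAP) (divalent ruthenium; the BINAP hand matched to the substrate, H2 under pressure, CH2Cl2) would deliver both hydrogens to the face opposite the aryl group and give 12 directly. This catalyst class needs a coordinating carbonyl and should leave the chromene olefin alone. Any (3R,5S)-lactone F3 still formed would be separated by chromatography, equilibrated with DBU, and separated again, returning material to 12.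

**Step 8.** Enolisation of the open hydroxy aldehyde could epimerise C3, because the lactol is held closed by its fully substituted C5 and the homologation will be slow. Fallback: from 13, Wittig chloromethylenation with Ph3P=CHCl (from the phosphonium chloride and KN(SiMe3)2, THF, 0 °C) gives (2S,4S)-6-chloro-2-(7-methoxy-2,2-dimethyl-2H-chromen-6-yl)-4-methylhex-5-en-2-ol F4 as an E/Z mixture. Dehydrochlorination with LiN(i-Pr)2 (3 equiv, THF, −78 to 0 °C) returns to the route at 14.

**Step 10.** Oxidative dimerisation of the alkyne, slow oxidative addition to the electron-rich iodoresorcinol, or competing addition of the tertiary hydroxyl to the activated alkyne could lower the efficiency. Fallback: coupling and ring closure are separated. From 16, acetylation (Ac2O, pyridine) gives 4-acetyl-6-iodo-1,3-phenylene diacetate F5. Its Sonogashira coupling with 14 at room temperature gives 4-acetyl-6-[(3S,5S)-5-hydroxy-5-(7-methoxy-2,2-dimethyl-2H-chromen-6-yl)-3-methylhex-1-yn-1-yl]-1,3-phenylene diacetate F6. Treatment with K2CO3 in MeOH at 50 °C removes both acetates and closes the furan through the phenoxide without palladium, passing through 17 to 18.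

**Step 2.** The [3,3] shift may go partly to the position between the two oxygens and give the angular 5-methoxy chromene. Fallback: the pyran ring is built by acylation instead. From 1, 3-methylbut-2-enoic acid in MeSO3H/P2O5 at 70 °C should acylate para to the methoxy group and close by oxa-Michael addition to 6-bromo-7-methoxy-2,2-dimethylchroman-4-one F7. Reduction with NaBH4 gives 6-bromo-7-methoxy-2,2-dimethylchroman-4-ol F8, and dehydration with catalytic p-TsOH in refluxing toluene returns to the route at 5.

## Further compounds

F1 | step 5 | racemic 5-(7-methoxy-2,2-dimethyl-2H-chromen-6-yl)-3,5-dimethylfuran-2(5H)-one | COc1cc2OC(C)(C)C=Cc2cc1C1(C)OC(=O)C(C)=C1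
F2 | step 5 | (5R)-5-(7-methoxy-2,2-dimethyl-2H-chromen-6-yl)-3,5-dimethylfuran-2(5H)-one | COc1cc2OC(C)(C)C=Cc2cc1[C@]1(C)OC(=O)C(C)=C1
F3 | step 6 | (3R,5S)-5-(7-methoxy-2,2-dimethyl-2H-chromen-6-yl)-3,5-dimethyldihydrofuran-2(3H)-one | COc1cc2OC(C)(C)C=Cc2cc1[C@@]1(C)OC(=O)[C@H](C)C1
F4 | step 8 | (2S,4S)-6-chloro-2-(7-methoxy-2,2-dimethyl-2H-chromen-6-yl)-4-methylhex-5-en-2-ol (E/Z mixture) | COc1cc2OC(C)(C)C=Cc2cc1[C@@](C)(O)C[C@H](C)C=CCl
F5 | step 10 | 4-acetyl-6-iodo-1,3-phenylene diacetate | CC(=O)Oc1cc(OC(C)=O)c(C(C)=O)cc1I
F6 | step 10 | 4-acetyl-6-[(3S,5S)-5-hydroxy-5-(7-methoxy-2,2-dimethyl-2H-chromen-6-yl)-3-methylhex-1-yn-1-yl]-1,3-phenylene diacetate | COc1cc2OC(C)(C)C=Cc2cc1[C@@](C)(O)C[C@H](C)C#Cc1cc(C(C)=O)c(OC(C)=O)cc1OC(C)=O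
F7 | step 2 | 6-bromo-7-methoxy-2,2-dimethylchroman-4-one | COc1cc2OC(C)(C)CC(=O)c2cc1Br
F8 | step 2 | 6-bromo-7-methoxy-2,2-dimethylchroman-4-ol (racemic) | COc1cc2OC(C)(C)CC(O)c2cc1Br
A1 | alternative 1 | {5-acetyl-4-hydroxy-2-[(2S,4S)-4-(7-methoxy-2,2-dimethyl-2H-chromen-6-yl)-2-methyl-4-(triethylsilyloxy)pentanoyloxy]benzyl}triphenylphosphonium bromide | COc1cc2OC(C)(C)C=Cc2cc1[C@@](C)(O[Si](CC)(CC)CC)C[C@H](C)C(=O)Oc1cc(O)c(C(C)=O)cc1C[P+](c1ccccc1)(c1ccccc1)c1ccccc1.[Br-]
A2 | alternative 1 | 1-{6-hydroxy-2-[(2S,4S)-4-(7-methoxy-2,2-dimethyl-2H-chromen-6-yl)-4-(triethylsilyloxy)pentan-2-yl]-1-benzofuran-5-yl}ethan-1-one | COc1cc2OC(C)(C)C=Cc2cc1[C@@](C)(O[Si](CC)(CC)CC)C[C@H](C)c1cc2cc(C(C)=O)c(O)cc2o1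
A3 | alternative 2 | (E)-1-(7-methoxy-2,2-dimethyl-2H-chromen-6-yl)but-2-en-1-one | COc1cc2OC(C)(C)C=Cc2cc1C(=O)/C=C/C
A4 | alternative 2 | 5-(2-methyl-1,3-dioxolan-2-yl)-2-(4,4,5,5-tetramethyl-1,3,2-dioxaborolan-2-yl)-6-(triisopropylsilyloxy)-1-benzofuran | CC1(C)OB(OC1(C)C)c1cc2cc(C3(C)OCCO3)c(O[Si](C(C)C)(C(C)C)C(C)C)cc2o1
A5 | alternative 2 | (3S)-1-(7-methoxy-2,2-dimethyl-2H-chromen-6-yl)-3-[5-(2-methyl-1,3-dioxolan-2-yl)-6-(triisopropylsilyloxy)-1-benzofuran-2-yl]butan-1-one | COc1cc2OC(C)(C)C=Cc2cc1C(=O)C[C@H](C)c1cc2cc(C3(C)OCCO3)c(O[Si](C(C)C)(C(C)C)C(C)C)cc2o1
A6 | alternative 2 | (2S,4S)-2-(7-methoxy-2,2-dimethyl-2H-chromen-6-yl)-4-[5-(2-methyl-1,3-dioxolan-2-yl)-6-(triisopropylsilyloxy)-1-benzofuran-2-yl]pentan-2-ol | COc1cc2OC(C)(C)C=Cc2cc1[C@@](C)(O)C[C@H](C)c1cc2cc(C3(C)OCCO3)c(O[Si](C(C)C)(C(C)C)C(C)C)cc2o1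
A7 | alternative 3 | (1S,3S)-1-(7-methoxy-2,2-dimethyl-2H-chromen-6-yl)-3-[5-(2-methyl-1,3-dioxolan-2-yl)-6-(triisopropylsilyloxy)-1-benzofuran-2-yl]butyl diisopropylcarbamate | COc1cc2OC(C)(C)C=Cc2cc1[C@@H](OC(=O)N(C(C)C)C(C)C)C[C@H](C)c1cc2cc(C3(C)OCCO3)c(O[Si](C(C)C)(C(C)C)C(C)C)cc2o1
A8 | alternative 3 | 2,4,4,5,5-pentamethyl-1,3,2-dioxaborolane | CB1OC(C)(C)C(C)(C)O1
A9 | alternative 3 | 2-{(2R,4S)-2-(7-methoxy-2,2-dimethyl-2H-chromen-6-yl)-4-[5-(2-methyl-1,3-dioxolan-2-yl)-6-(triisopropylsilyloxy)-1-benzofuran-2-yl]pentan-2-yl}-4,4,5,5-tetramethyl-1,3,2-dioxaborolane | COc1cc2OC(C)(C)C=Cc2cc1[C@@](C)(B1OC(C)(C)C(C)(C)O1)C[C@H](C)c1cc2cc(C3(C)OCCO3)c(O[Si](C(C)C)(C(C)C)C(C)C)cc2o1
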